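The route rests on the disconnection of the C3–C1' bond between the chromanone (rings A and C) and the chromene aryl ring (ring B). Because C3 lies α to the C4 carbonyl, a racemic 3-bromochroman-4-one can be funnelled through a planar, carbonyl-stabilised C3 radical. A catalyst made from NiCl2·glyme and a chiral pybox ligand couples it with the arylzinc made from a 6-bromo-8-silyloxy-2,2-dimethylchromene. This joins the two fully elaborated halves and sets the only stereocentre (3R) in one base-free operation at −30 °C that spares this enolisable centre. The precursors are an α-bromo ketone and an aryl bromide; only desilylation follows.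

Key step: step 8

Remark: the absolute sense of induction of the pybox ligand on this cyclic bromide cannot be fixed by analogy; the (4R,5R)-ligand is written on the assumption that it delivers (3R), and its mirror image would be used otherwise.

Step 1
Reactants: 1 2',4'-dihydroxy-6'-methoxyacetophenone
Product: 2 1-{2-hydroxy-6-methoxy-4-[(triisopropylsilyl)oxy]phenyl}ethan-1-one
Conditions: TIPSCl, imidazole, DMF, 0 °C to 25 °C
Reagents that add atoms: chlorotriisopropylsilane, CC(C)[Si](Cl)(C(C)C)C(C)C
Why: Selective silylation of the free para-hydroxyl should occur because the ortho-hydroxyl is held in a hydrogen bond to the acetyl carbonyl, and the bulky TIPS ether is chosen to survive steps 2 and 3.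

Step 2
Reactants: 2 1-{2-hydroxy-6-methoxy-4-[(triisopropylsilyl)oxy]phenyl}ethan-1-one
Product: 4 5-methoxy-7-[(triisopropylsilyl)oxy]-4H-chromen-4-one, via enaminone 3 (not isolated)
Conditions: DMF-DMA, toluene, 95 °C; concentrate; then HCl (aq), CH2Cl2, 25 °C
Reagents that add atoms: N,N-dimethylformamide dimethyl acetal, COC(OC)N(C)C
Why: Condensation of the methyl ketone with the amide acetal gives the enaminone, and acid-promoted addition of the ortho-phenol with loss of dimethylamine closes the pyranone (enaminone route to chromones), the reagent supplying C2.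

Step 3
Reactants: 4 5-methoxy-7-[(triisopropylsilyl)oxy]-4H-chromen-4-one
Product: 6 rac-3-bromo-5-methoxy-7-[(triisopropylsilyl)oxy]chroman-4-one, via lithium enolate 5 (not isolated)
Conditions: LiBH(s-Bu)3, THF, −78 °C; then NBS, THF, −78 °C; NH4Cl (aq)
Reagents that add atoms: N-bromosuccinimide, O=C1CCC(=O)N1Br
Why: Conjugate hydride addition of the hindered borohydride to C2 of the vinylogous ester (attack at C4 is disfavoured by the flanking 5-methoxy group) should give the C3 enolate regiospecifically, which NBS brominates at C3 faster than ring A (reductive α-bromination); a racemic bromide is all that the stereoconvergent step 8 needs.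

Step 4
Reactants: 7 4-bromo-2-methoxyphenol
Product: 8 4-bromo-2-methoxy-1-[(2-methylbut-3-yn-2-yl)oxy]benzene
Conditions: 3-chloro-3-methylbut-1-yne, K2CO3, KI, CuI (cat.), acetone, reflux
Reagents that add atoms: 3-chloro-3-methylbut-1-yne, C#CC(C)(C)Cl
Why: Copper-assisted O-alkylation of the phenoxide with the tertiary propargylic chloride should give the aryl 1,1-dimethylpropargyl ether, the only free hydroxyl being the one para to bromine.

Step 5
Reactants: 8 4-bromo-2-methoxy-1-[(2-methylbut-3-yn-2-yl)oxy]benzene
Product: 9 6-bromo-8-methoxy-2,2-dimethyl-2H-chromene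
Conditions: N,N-diethylaniline, 190 °C
Reagents that add atoms: none
Why: Aromatic propargyl Claisen rearrangement followed by 1,5-hydrogen shift and oxa-6π electrocyclisation should give the 2,2-dimethylchromene as a single regioisomer, because the other ortho position is blocked by the methoxy group.

Step 6
Reactants: 9 6-bromo-8-methoxy-2,2-dimethyl-2H-chromene
Product: 10 6-bromo-2,2-dimethyl-2H-chromen-8-ol
Conditions: NaSEt, DMF, 120 °C; then HCl (aq) work-up
Reagents that add atoms: none
Why: SN2 demethylation of the aryl methyl ether by thiolate is chosen because Lewis acids would attack the acid-sensitive chromene, while the unactivated aryl bromide should not undergo substitution.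

Step 7
Reactants: 10 6-bromo-2,2-dimethyl-2H-chromen-8-ol
Product: 11 [(6-bromo-2,2-dimethyl-2H-chromen-8-yl)oxy](tert-butyl)dimethylsilane
Conditions: TBSCl, imidazole, DMF, 25 °C
Reagents that add atoms: tert-butylchlorodimethylsilane, CC(C)(C)[Si](C)(C)Cl
Why: Standard silylation of the phenol gives an ether that is inert to magnesium insertion and is cleaved by fluoride at the end.

Step 8
Reactants: 6 rac-3-bromo-5-methoxy-7-[(triisopropylsilyl)oxy]chroman-4-one; 11 [(6-bromo-2,2-dimethyl-2H-chromen-8-yl)oxy](tert-butyl)dimethylsilane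
Product: 14 (3R)-3-{8-[(tert-butyldimethylsilyl)oxy]-2,2-dimethyl-2H-chromen-6-yl}-5-methoxy-7-[(triisopropylsilyl)oxy]-2,3-dihydro-4H-chromen-4-one, via arylmagnesium bromide 12 (not isolated), via arylzinc iodide 13 (not isolated)
Conditions: 11, Mg, LiCl, THF, 25 °C; ZnI2, THF, 0 °C; then 6, NiCl2·glyme (5 mol %), 2,6-bis[(4R,5R)-4-(methoxymethyl)-5-phenyl-4,5-dihydrooxazol-2-yl]pyridine (6.5 mol %), glyme/THF, −30 °C
Reagents that add atoms: none
Why: Magnesium insertion into 11 and transmetalation with ZnI2 give the arylzinc iodide, which hands its aryl group to the pybox-bound nickel centre formed from NiCl2·glyme; the resulting aryl complex of monovalent nickel abstracts bromine from either enantiomer of 6 to give the same planar, C4-carbonyl-conjugated C3 radical, which is captured by the chiral aryl nickel centre and released by reductive elimination from trivalent nickel with formation of the C3–C1' bond. The closest known reaction type is the enantioconvergent Negishi α-arylation of racemic secondary α-bromo ketones with arylzinc iodides catalysed by NiCl2·glyme and a pybox ligand, which gives enolisable tertiary α-aryl ketones. No ring is closed. The new stereocentre C3 is set under catalyst control by the C2-symmetric pybox ligand, the configuration of the bromide being erased at the radical stage. The step needs enantioselectivity, survival of the configurationally labile product and suppression of β-elimination of the ring oxygen or of HBr; the absence of a Brønsted base, the weakly basic arylzinc, −30 °C and an aryl nucleophile with hydrogen at both positions ortho to C1' should secure these. The ring-locked geometry of the C3 radical is the main uncertainty for the level of induction.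

Step 9
Reactants: 14 (3R)-3-{8-[(tert-butyldimethylsilyl)oxy]-2,2-dimethyl-2H-chromen-6-yl}-5-methoxy-7-[(triisopropylsilyl)oxy]-2,3-dihydro-4H-chromen-4-one
Product: 15 (3R)-7-hydroxy-3-(8-hydroxy-2,2-dimethyl-2H-chromen-6-yl)-5-methoxy-2,3-dihydro-4H-chromen-4-one
Conditions: HF·pyridine, pyridine, THF, 0 °C to 25 °C
Reagents that add atoms: none
Why: Fluoride cleavage of both aryl silyl ethers under buffered, weakly acidic conditions generates neither phenoxide nor enolate, so the C3 stereocentre and the chromene should both survive.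

Compound list
1 | 2',4'-dihydroxy-6'-methoxyacetophenone | CC(=O)c1c(O)cc(O)cc1OC | starting material
2 | 1-{2-hydroxy-6-methoxy-4-[(triisopropylsilyl)oxy]phenyl}ethan-1-one | CC(=O)c1c(O)cc(O[Si](C(C)C)(C(C)C)C(C)C)cc1OC | intermediate
3 | (E)-3-(dimethylamino)-1-{2-hydroxy-6-methoxy-4-[(triisopropylsilyl)oxy]phenyl}prop-2-en-1-one (enaminone) | CN(C)/C=C/C(=O)c1c(O)cc(O[Si](C(C)C)(C(C)C)C(C)C)cc1OC | intermediate
4 | 5-methoxy-7-[(triisopropylsilyl)oxy]-4H-chromen-4-one | COc1cc(O[Si](C(C)C)(C(C)C)C(C)C)cc2occc(=O)c12 | intermediate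
5 | lithium 5-methoxy-7-[(triisopropylsilyl)oxy]-2H-chromen-4-olate (lithium enolate) | COc1cc(O[Si](C(C)C)(C(C)C)C(C)C)cc2OCC=C(O[Li])c12 | intermediate
6 | rac-3-bromo-5-methoxy-7-[(triisopropylsilyl)oxy]chroman-4-one | COc1cc(O[Si](C(C)C)(C(C)C)C(C)C)cc2OCC(Br)C(=O)c12 | intermediate
7 | 4-bromo-2-methoxyphenol | COc1cc(Br)ccc1O | starting material
8 | 4-bromo-2-methoxy-1-[(2-methylbut-3-yn-2-yl)oxy]benzene | COc1cc(Br)ccc1OC(C)(C)C#C | intermediate
9 | 6-bromo-8-methoxy-2,2-dimethyl-2H-chromene | COc1cc(Br)cc2C=CC(C)(C)Oc12 | intermediate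
10 | 6-bromo-2,2-dimethyl-2H-chromen-8-ol | Oc1cc(Br)cc2C=CC(C)(C)Oc12 | intermediate
11 | [(6-bromo-2,2-dimethyl-2H-chromen-8-yl)oxy](tert-butyl)dimethylsilane | CC(C)(C)[Si](C)(C)Oc1cc(Br)cc2C=CC(C)(C)Oc12 | intermediate
12 | {8-[(tert-butyldimethylsilyl)oxy]-2,2-dimethyl-2H-chromen-6-yl}magnesium bromide | CC(C)(C)[Si](C)(C)Oc1cc([Mg]Br)cc2C=CC(C)(C)Oc12 | intermediate
13 | {8-[(tert-butyldimethylsilyl)oxy]-2,2-dimethyl-2H-chromen-6-yl}zinc iodide | CC(C)(C)[Si](C)(C)Oc1cc([Zn]I)cc2C=CC(C)(C)Oc12 | intermediate
14 | (3R)-3-{8-[(tert-butyldimethylsilyl)oxy]-2,2-dimethyl-2H-chromen-6-yl}-5-methoxy-7-[(triisopropylsilyl)oxy]-2,3-dihydro-4H-chromen-4-one | COc1cc(O[Si](C(C)C)(C(C)C)C(C)C)cc2c1C(=O)[C@H](c1cc(O[Si](C)(C)C(C)(C)C)c3c(c1)C=CC(C)(C)O3)CO2 | intermediate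
15 | (3R)-7-hydroxy-3-(8-hydroxy-2,2-dimethyl-2H-chromen-6-yl)-5-methoxy-2,3-dihydro-4H-chromen-4-one (CNP0113665.2) | COc1cc(O)cc2c1C(=O)[C@H](c1cc(O)c3c(c1)C=CC(C)(C)O3)CO2 | target

Total step count: 9 steps.
Longest linear sequence: 6 steps (steps 4, 5, 6, 7, 8 and 9, from 7).

Steps most likely to fail

Step 8. The risk is low facial discrimination at the ring-locked C3 radical, ring opening by β-elimination of the aryloxide from a C3-bound nickel intermediate, or reductive loss of bromine. The fallback forms the same bond at the sp2 level and sets C3 afterwards by known chemistry. It sets out from 2 and 11. Enaminone 3 is made as in step 2 and cyclised with I2 (CHCl3, 25 °C) to 3-iodo-5-methoxy-7-[(triisopropylsilyl)oxy]-4H-chromen-4-one F1. Bromide 11 is borylated (bis(pinacolato)diboron, Pd(dppf)Cl2, KOAc, dioxane, 80 °C) to tert-butyl{[2,2-dimethyl-6-(4,4,5,5-tetramethyl-1,3,2-dioxaborolan-2-yl)-2H-chromen-8-yl]oxy}dimethylsilane F2. Suzuki–Miyaura coupling of F1 with F2 (Pd(dppf)Cl2, K3PO4, dioxane/water, 60 °C) should give 3-{8-[(tert-butyldimethylsilyl)oxy]-2,2-dimethyl-2H-chromen-6-yl}-5-methoxy-7-[(triisopropylsilyl)oxy]-4H-chromen-4-one F3. Asymmetric transfer hydrogenation of F3 (RuCl(p-cymene)[(R,R)-TsDPEN], HCO2H/Et3N, 40 °C) should reduce C2=C3 and then C4=O with dynamic kinetic resolution at C3. The catalyst fixes C4 as R and the cis relationship then fixes C3 as R, giving (3R,4R)-3-{8-[(tert-butyldimethylsilyl)oxy]-2,2-dimethyl-2H-chromen-6-yl}-5-methoxy-7-[(triisopropylsilyl)oxy]chroman-4-ol F4. Dess–Martin oxidation of F4 (CH2Cl2, NaHCO3, 0 °C) returns to the route at 14.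

Step 3. The risk is competing 1,2-reduction, bromination of the electron-rich ring A or double bromination, and loss of HBr back to the chromone on isolation. The fallback separates reduction from halogenation and sets out from 4. Hydrogenation of the C2=C3 bond (H2, Pd/C, EtOAc) gives 5-methoxy-7-[(triisopropylsilyl)oxy]chroman-4-one F5. Soft enolisation of F5 (TMSOTf, Et3N, CH2Cl2, 0 °C) gives triisopropyl({5-methoxy-4-[(trimethylsilyl)oxy]-2H-chromen-7-yl}oxy)silane F6. NBS (THF, −78 °C) brominates F6, a neutral enol ether, at C3, rejoining the route at 6.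

Step 4. The risk is slow substitution at the tertiary propargylic chloride with competing elimination to the enyne, leaving phenol unconsumed. The fallback sets out from 7 and builds the pyran ring without a propargyl ether. It uses ortho-selective condensation with 3-methylbut-2-enal templated by PhB(OH)2 (AcOH, toluene, reflux, removal of water), in which an ortho-quinone methide closes by oxa-6π electrocyclisation. This should give the chromene directly and rejoins the route at 9, bypassing steps 4 and 5.

Further compounds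
F1 | step 8 | 3-iodo-5-methoxy-7-[(triisopropylsilyl)oxy]-4H-chromen-4-one | COc1cc(O[Si](C(C)C)(C(C)C)C(C)C)cc2occ(I)c(=O)c12
F2 | step 8 | tert-butyl{[2,2-dimethyl-6-(4,4,5,5-tetramethyl-1,3,2-dioxaborolan-2-yl)-2H-chromen-8-yl]oxy}dimethylsilane | CC(C)(C)[Si](C)(C)Oc1cc(B3OC(C)(C)C(C)(C)O3)cc2C=CC(C)(C)Oc12
F3 | step 8 | 3-{8-[(tert-butyldimethylsilyl)oxy]-2,2-dimethyl-2H-chromen-6-yl}-5-methoxy-7-[(triisopropylsilyl)oxy]-4H-chromen-4-one | COc1cc(O[Si](C(C)C)(C(C)C)C(C)C)cc2occ(-c3cc(O[Si](C)(C)C(C)(C)C)c4OC(C)(C)C=Cc4c3)c(=O)c12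
F4 | step 8 | (3R,4R)-3-{8-[(tert-butyldimethylsilyl)oxy]-2,2-dimethyl-2H-chromen-6-yl}-5-methoxy-7-[(triisopropylsilyl)oxy]chroman-4-ol | COc1cc(O[Si](C(C)C)(C(C)C)C(C)C)cc2c1[C@H](O)[C@H](c1cc(O[Si](C)(C)C(C)(C)C)c3c(c1)C=CC(C)(C)O3)CO2
F5 | step 3 | 5-methoxy-7-[(triisopropylsilyl)oxy]chroman-4-one | COc1cc(O[Si](C(C)C)(C(C)C)C(C)C)cc2OCCC(=O)c12
F6 | step 3 | triisopropyl({5-methoxy-4-[(trimethylsilyl)oxy]-2H-chromen-7-yl}oxy)silane | COc1cc(O[Si](C(C)C)(C(C)C)C(C)C)cc2OCC=C(O[Si](C)(C)C)c12
F0 | step 4 | none | none
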